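## Structural features

The target is a eudesmane-type ester built on a trans-fused decalin; ring A (C1–C5, C10) and ring B (C5–C10) share the C5–C10 bond (terpene numbering throughout). Ring A carries a secondary 3α-acyloxy group next to a tertiary carbinol at C4 (4α-OH, 4β-CH3). Ring B carries the C8 ketone conjugated with the exocyclic, tetrasubstituted C7=C11 isopropylidene. Four ring stereocentres are contiguous (C3, C4, C5, C10): the two oxygens are cis on the α-face, H-5 is α, and the angular methyl on the quaternary C10 is β and 1,3-diaxial to the C4 methyl. A fifth stereocentre lies β to the carbonyl of the (S)-3-methylpentanoyl chain. The fragile parts are the α-alkylidene ketone (deconjugation under base, conjugate addition), the tertiary C4 alcohol (dehydration under acid) and the ester beside a free hydroxyl (hydrolysis, migration). The real difficulty is the absolute configuration of the quaternary C10 together with its trans relation to C5; C3 and C4 can then be relayed from the angular methyl. The key step uses the fact that, with C4 as a ketone in ring A, C10 is the β-carbon and C5 the α-carbon of an enone, so the C10 methyl and the C6 chain can be introduced one after the other, and the two arms (C9–C8 on C10, C6–C7≡C11 on C5) are the two halves of ring B.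

## Logic of the disconnections

**18 to 15 and 16.** The C3–O acyl bond is cut. The ester is the most labile bond, and the side-chain stereocentre is bought with 16. This removes six carbons and one stereocentre and makes the route convergent at the end. The forward step must acylate the axial secondary 3α-hydroxyl and leave the tertiary 4α-hydroxyl alone; activation of 16 as 17 serves this, and the β-stereocentre of the acid cannot epimerize.

**15 to 14.** Both C–O bonds at C3 and C4 are cut back to the C3=C4 alkene. A cis-diol on the face opposite the angular methyl is what a suprafacial osmylation of this alkene should deliver. Two stereocentres disappear. The forward step must attack the trisubstituted alkene and not the C7=C11 alkene, and from the α-face.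

**14 to 13.** No skeletal bond is cut; C8 is taken from ketone to alcohol, because the alcohol is the direct product of an aldehyde–alkyne coupling. The demand is an oxidant that touches neither alkene.

**13 to 12.** The C7–C8 bond and the C11–CH3 bond are cut. Both lie at the tetrasubstituted alkene, so one alkylative aldehyde–alkyne cyclization closes ring B and completes the isopropylidene. The bicycle is reduced to a monocyclic ring A with two arms. The forward step must close a six-membered ring at nickel, transfer a zinc-bound methyl to C11 and tolerate the C3=C4 alkene.

**12 to 11.** The C8 carbonyl is returned to its dioxolane. The aldehyde has to stay masked through the organometallic steps. The demand is hydrolysis without migration of, or attack by, the trisubstituted alkene.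

**11 to 10 to 8 (through 9).** The C4–C15 bond is cut. A methyl on an sp2 carbon can come from a ketone through its enol triflate, and the alkene position is fixed by kinetic enolization toward C3. This returns the ring A ketone that the key step produces. The forward steps must deprotonate at C3 and not at C5, and couple in the presence of the alkyne and the acetal.

**8 to 4 and 5 (through 6 and 7).** The C10–C14 and C5–C6 bonds are cut. C10 is β and C5 is α to the C4 carbonyl, so an aluminium-bound methyl and 5 can be added in one flask. Two bonds and two stereocentres are removed and the precursor 4 is flat and achiral. The forward step needs enantiofacial control by a chiral copper catalyst, a regiodefined enolate, and C6 placed trans to C9.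

**4 to 1 and 2 (through 3).** The C9–C10 bond is cut. Addition of 2 to the vinylogous ester 1 with carbonyl transposition gives the 3-substituted enone in one step from two commercial materials. The demand is that the dioxolane outlives a brief acidic work-up.

## Other disconnections considered

**Alternative 1:** The cut runs through C4–C5 and C9–C10, so both rings would arise in one cationic event from the acyclic ketone A2, (3R,6E)-3-(benzyloxy)-10-(tert-butyldimethylsilyloxy)-6-methylundeca-6,10-dien-2-one.
- **Forward step.** A chelating aluminium or tin Lewis acid would hold the C4 carbonyl and the C3 benzyloxy oxygen in a five-membered chelate. C5 of the (E)-alkene would attack C4, and the tertiary C10 cation would be captured by C9 of the silyl enol ether, giving the decalone A1.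
- **In favour.** One stereocentre (C3) would set C4 through the chelate, and C5 and C10 through chair-like anti addition across the (E)-alkene. The cis C3–O/C4–OH pair and the trans ring fusion would appear together, with the two oxygens already differentiated. On stereochemical economy this is better than the chosen plan, which needs a separate osmylation and a late mono-acylation.
- **Against.** A silyl enol ether is a far better nucleophile than a trisubstituted alkene, so direct aldol-type attack on the activated ketone, or loss of the silyl group, can pre-empt the intended order of events. The α-alkoxy ketone may epimerize under the Lewis acid. A2 is an enantiopure, geometrically defined chain that itself would need roughly six to eight steps. A1 lacks the isopropylidene, which requires a regioselective aldol condensation at C7, and the benzyl ether must then be removed beside a reducible enone.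
- **Comparison.** On structure, it would create two rings and four stereocentres at once, against two bonds and two stereocentres in step 2. On mechanism, it rests on a cation cascade of doubtful chemoselectivity, against a catalytic conjugate addition of established scope. On step economy, the number of steps after the key event is about equal, but the total is probably longer.

**Alternative 2:** The cut is the C3–C4 bond, leading to the keto aldehyde A4, 3-[(7R,8R)-8-acetyl-7-methyl-1,4-dioxaspiro[4.5]decan-7-yl]propanal, built on a finished ring B.
- **Forward step.** A divalent samarium reductant would form the ketyls, and their coupling would close ring A as the diol A3.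
- **In favour.** The diol would form directly, with no alkene intermediate and no osmium. Samarium-bridged pinacol closures of six-membered rings normally give the cis-diol, so on the C3/C4 relationship it is the equal of osmylation.
- **Against.** The configuration of C4 relative to C5 and C10 is the weak point. The required product has the C4 methyl axial and syn to the C10 methyl, so the transition state leading to it carries a methyl/methyl 1,3-diaxial contact, while the competing one places the smaller O–Sm group axial. The diol may therefore form on the β-face. In the chosen plan the same angular methyl helps, because it screens the β-face from OsO4. A4 also needs the C10 quaternary centre and its relation to C5 set enantioselectively beforehand, which moves the main problem into the precursor. After A3, the ketal must be removed and the isopropylidene and the ester added.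
- **Comparison.** On structure, it forms one bond, one ring and two stereocentres. On mechanism, it is reliable for ring closure but uncertain for the C4 configuration. On step economy, it is equal at best and probably a few steps longer.

**Alternative 3:** The cut is C9–C10, made with a sacrificial C5–C8 bond.
- **Forward step.** Irradiation of 3-methylcyclohex-2-en-1-one A5 with propa-1,2-diene A6 would give the head-to-head [2+2] adduct A7, 6-methyl-8-methylidenebicyclo[4.2.0]octan-2-one. Ozonolysis to the strained β-diketone A8 and alkoxide-induced retro-Claisen cleavage of C5–C8 would then give the keto ester A9, methyl [(1S)-1-methyl-3-oxocyclohexyl]acetate.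
- **In favour.** The feedstocks are very cheap and no pyrophoric organometallic is needed; on cost and reagent hazard it is better than the chosen plan. C8 arrives at the acid oxidation level, which suits a later Claisen-type closure of ring B that would give the C8 ketone without a redox step; that point is also better.
- **Against.** The photoadduct is racemic unless a chiral Lewis acid variant is developed, so the C10 configuration would need a resolution. Three steps are spent to reach A9, which stands at the same stage as the conjugate adduct of the chosen plan. A9 has no regiodefined enolate, so placing C6 at C5 and not at C3 would cost blocking or directing steps. Gaseous A6 and photochemical scale-up add practical burden.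
- **Comparison.** On structure, it forms one lasting bond and one stereocentre, against two of each. On mechanism, it is robust but not enantioselective. On step economy, it is clearly longer.

Key step: step 2

Assumption: the sense of induction of the copper–phosphoramidite catalyst on 4 is taken by analogy with simpler 3-alkylcyclohexenones; whichever ligand antipode delivers methyl to the Si face of C3 of 4 is used, both being accessible.

Remark on the structures: the descriptors of the key-step product, (2R,3R), were checked against the target (C5 and C10 both R there) and agree; no structure needed correction.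

## Route

**Step 1**
Reactants: 1 3-ethoxycyclohex-2-en-1-one; 2 (1,3-dioxolan-2-ylmethyl)magnesium bromide
Product: 4 3-(1,3-dioxolan-2-ylmethyl)cyclohex-2-en-1-one, via bromomagnesium 1,2-adduct 3 (not isolated)
Conditions: 2 (1.3 equiv), THF, 0 °C → rt; then 1 M aq. HCl, 0 °C, 15 min
Reagents that add atoms: water, O
Why: Stork–Danheiser sequence: 1,2-addition to the vinylogous ester gives 3, and cold dilute acid hydrolyses the enol ether and eliminates the tertiary hydroxyl with carbonyl transposition. The dioxolane should survive because this hydrolysis is much faster than acetal cleavage under the same conditions.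

**Step 2**
Reactants: 4 3-(1,3-dioxolan-2-ylmethyl)cyclohex-2-en-1-one; 5 1-bromobut-2-yne
Product: 8 (2R,3R)-2-(but-2-yn-1-yl)-3-(1,3-dioxolan-2-ylmethyl)-3-methylcyclohexan-1-one, via dimethylaluminium enolate 6 (not isolated), via lithium aluminate enolate 7 (not isolated)
Conditions: copper thiophene-2-carboxylate Cu(O2CC4H3S) (5 mol%), N,N-bis(1-phenylethyl)dibenzo[d,f][1,3,2]dioxaphosphepin-6-amine (one antipode, 10 mol%), Me3Al (1.5 equiv), Et2O, −30 °C; then THF, MeLi (1.5 equiv), 0 °C; then 5 (2 equiv), DMPU, 0 °C → rt; aq. NH4Cl/potassium sodium tartrate
Reagents that add atoms: trimethylaluminium, C[Al](C)C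
Why: Me3Al transmetalates to the ligand-bound monovalent copper, the methylcopper species binds the enone, oxidative addition at C10 gives a trivalent copper β-alkyl enolate, and reductive elimination forms C10–CH3 and releases the dimethylaluminium enolate 6 with the C4=C5 double bond fixed. MeLi converts 6 into the more nucleophilic aluminate/lithium enolate 7, which displaces bromide from 5 by SN2 at the propargylic CH2 and forms C5–C6. The closest known reaction type is the copper-catalysed asymmetric conjugate addition of trialkylaluminium reagents to 3-substituted cyclohex-2-enones with alkylation of the resulting enolate; no ring is closed. C10 is controlled by the chiral ligand on copper, which must deliver methyl to the Si face of C3 of 4 to give the R centre. C5 is controlled by the substrate: in the half-chair enolate the electrophile should enter axially, anti to the pseudoaxial CH2-dioxolane arm and past the smaller pseudoequatorial methyl, so that C6 ends trans to C9 (R at C5); the centre stays correctable by base equilibration beside the ketone. The step needs 1,4- over 1,2-addition (copper catalysis in Et2O at low temperature), alkylation at C5 and not C3 (regiospecific enolate; a reactive propargylic bromide with DMPU should outrun proton transfer), monoalkylation (the product is a hindered ketone), and survival of the acetal (ether solvent and low temperature temper the Lewis acidity of aluminium).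

**Step 3**
Reactants: 8 (2R,3R)-2-(but-2-yn-1-yl)-3-(1,3-dioxolan-2-ylmethyl)-3-methylcyclohexan-1-one
Product: 10 (5R,6R)-6-(but-2-yn-1-yl)-5-(1,3-dioxolan-2-ylmethyl)-5-methylcyclohex-1-en-1-yl trifluoromethanesulfonate, via potassium enolate 9 (not isolated)
Conditions: KN(SiMe3)2, THF, −78 °C; then PhNTf2, −78 → 0 °C
Reagents that add atoms: N-phenylbis(trifluoromethanesulfonimide), O=S(=O)(N(c1ccccc1)S(=O)(=O)C(F)(F)F)C(F)(F)F
Why: Kinetic deprotonation with a bulky amide base should occur at the C3 methylene, not at the hindered C5 methine beside the quaternary carbon, and O-triflation of 9 fixes the alkene at C3=C4. C5 is not enolized under these conditions, so its configuration is kept.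

**Step 4**
Reactants: 10 (5R,6R)-6-(but-2-yn-1-yl)-5-(1,3-dioxolan-2-ylmethyl)-5-methylcyclohex-1-en-1-yl trifluoromethanesulfonate
Product: 11 2-{[(1R,2R)-2-(but-2-yn-1-yl)-1,3-dimethylcyclohex-3-en-1-yl]methyl}-1,3-dioxolane
Conditions: Fe(acac)3 (5 mol%), MeMgBr, THF/NMP, −30 → 0 °C
Reagents that add atoms: methylmagnesium bromide, C[Mg]Br
Why: Iron-catalysed Kumada-type cross-coupling of an alkenyl triflate with a methyl Grignard reagent is fast at low temperature, which should leave the internal alkyne and the acetal untouched. The C4–C15 bond forms with the alkene position retained.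

**Step 5**
Reactants: 11 2-{[(1R,2R)-2-(but-2-yn-1-yl)-1,3-dimethylcyclohex-3-en-1-yl]methyl}-1,3-dioxolane
Product: 12 2-[(1R,2R)-2-(but-2-yn-1-yl)-1,3-dimethylcyclohex-3-en-1-yl]acetaldehyde
Conditions: 1 M aq. HCl, THF, 0 °C → rt
Reagents that add atoms: water, O
Why: Acid-catalysed acetal hydrolysis of an unhindered aldehyde dioxolane proceeds under conditions mild enough that the trisubstituted alkene and the alkyne should not react. The aldehyde has no α-stereocentre to lose.

**Step 6**
Reactants: 12 2-[(1R,2R)-2-(but-2-yn-1-yl)-1,3-dimethylcyclohex-3-en-1-yl]acetaldehyde
Product: 13 (4aR,8aR)-5,8a-dimethyl-3-(propan-2-ylidene)-1,2,3,4,4a,7,8,8a-octahydronaphthalen-2-ol (both C8 epimers)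
Conditions: Ni(cod)2 (10 mol%), Me2Zn (2.5 equiv), THF, 0 °C, slow addition of 12; aq. NH4Cl
Reagents that add atoms: dimethylzinc, C[Zn]C
Why: Nickel-catalysed alkylative ynal cyclization: zerovalent nickel couples the aldehyde and the alkyne oxidatively (C7–C8, six-membered ring B), the oxanickelacycle transmetalates with Me2Zn, and reductive elimination places the new methyl on C11. Both alkene termini then carry methyl, so no geometric issue arises. The trans ring fusion follows from the trans arms set in step 2, and the C8 epimers converge in step 7.

**Step 7**
Reactants: 13 (4aR,8aR)-5,8a-dimethyl-3-(propan-2-ylidene)-1,2,3,4,4a,7,8,8a-octahydronaphthalen-2-ol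
Product: 14 (4aR,8aR)-5,8a-dimethyl-3-(propan-2-ylidene)-3,4,4a,7,8,8a-hexahydronaphthalen-2(1H)-one
Conditions: Dess–Martin periodinane, NaHCO3, CH2Cl2, 0 °C → rt
Reagents that add atoms: none
Why: Dess–Martin oxidation of a secondary allylic alcohol is neutral and mild, so neither alkene should migrate and the conjugated C7=C11 enone is formed directly. Oxidation at this point also deactivates C7=C11 toward the osmylation that follows.

**Step 8**
Reactants: 14 (4aR,8aR)-5,8a-dimethyl-3-(propan-2-ylidene)-3,4,4a,7,8,8a-hexahydronaphthalen-2(1H)-one
Product: 15 (4aR,5S,6R,8aR)-5,6-dihydroxy-5,8a-dimethyl-3-(propan-2-ylidene)octahydronaphthalen-2(1H)-one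
Conditions: OsO4 (5 mol%), 4-methylmorpholine N-oxide, acetone/H2O, rt
Reagents that add atoms: osmium tetroxide, O=[Os](=O)(=O)=O (catalytic oxygen carrier); 4-methylmorpholine N-oxide, C[N+]1([O-])CCOCC1; water, O
Why: Upjohn dihydroxylation: the suprafacial [3+2] osmylation makes O-3 and O-4 cis, and attack should come from the α-face because the axial C10 methyl screens the β-face of C4. The electron-rich trisubstituted C3=C4 alkene should react well ahead of the electron-poor, tetrasubstituted enone alkene.

**Step 9**
Reactants: 15 (4aR,5S,6R,8aR)-5,6-dihydroxy-5,8a-dimethyl-3-(propan-2-ylidene)octahydronaphthalen-2(1H)-one; 16 (3S)-3-methylpentanoic acid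
Product: 18 (1S,2R,4aR,8aR)-1-hydroxy-1,4a-dimethyl-6-oxo-7-(propan-2-ylidene)decahydronaphthalen-2-yl (3S)-3-methylpentanoate, via mixed anhydride 17 (not isolated)
Conditions: 16, 2,4,6-trichlorobenzoyl chloride, Et3N, THF, rt; then 15, DMAP, toluene, rt → 40 °C
Reagents that add atoms: none
Why: Yamaguchi esterification: DMAP attacks the aliphatic carbonyl of 17 and the acylpyridinium acylates the secondary 3α-hydroxyl, while the tertiary 4α-hydroxyl should be too hindered to react. The acid stereocentre is β to the carbonyl and cannot epimerize.

## Compound list

1 | 3-ethoxycyclohex-2-en-1-one | CCOC1=CC(=O)CCC1 | starting material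
2 | (1,3-dioxolan-2-ylmethyl)magnesium bromide | Br[Mg]CC1OCCO1 | starting material
3 | bromomagnesium 1-(1,3-dioxolan-2-ylmethyl)-3-ethoxycyclohex-2-en-1-olate (racemic 1,2-adduct) | CCOC1=CC(CC2OCCO2)(O[Mg]Br)CCC1 | intermediate (not isolated)
4 | 3-(1,3-dioxolan-2-ylmethyl)cyclohex-2-en-1-one | O=C1C=C(CC2OCCO2)CCC1 | intermediate
5 | 1-bromobut-2-yne | CC#CCBr | starting material
6 | dimethyl{[(3R)-3-(1,3-dioxolan-2-ylmethyl)-3-methylcyclohex-1-en-1-yl]oxy}alumane | C[Al](C)OC1=C[C@@](C)(CC2OCCO2)CCC1 | intermediate (not isolated)
7 | lithium trimethyl{[(3R)-3-(1,3-dioxolan-2-ylmethyl)-3-methylcyclohex-1-en-1-yl]oxy}aluminate | [Li+].C[Al-](C)(C)OC1=C[C@@](C)(CC2OCCO2)CCC1 | intermediate (not isolated)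
8 | (2R,3R)-2-(but-2-yn-1-yl)-3-(1,3-dioxolan-2-ylmethyl)-3-methylcyclohexan-1-one (butynyl cis to methyl, trans to the dioxolanylmethyl arm) | O=C1CCC[C@](C)(CC2OCCO2)[C@H]1CC#CC | intermediate
9 | potassium (5R,6R)-6-(but-2-yn-1-yl)-5-(1,3-dioxolan-2-ylmethyl)-5-methylcyclohex-1-en-1-olate | [K+].[O-]C1=CCC[C@](C)(CC2OCCO2)[C@H]1CC#CC | intermediate (not isolated)
10 | (5R,6R)-6-(but-2-yn-1-yl)-5-(1,3-dioxolan-2-ylmethyl)-5-methylcyclohex-1-en-1-yl trifluoromethanesulfonate | O=S(=O)(OC1=CCC[C@](C)(CC2OCCO2)[C@H]1CC#CC)C(F)(F)F | intermediate
11 | 2-{[(1R,2R)-2-(but-2-yn-1-yl)-1,3-dimethylcyclohex-3-en-1-yl]methyl}-1,3-dioxolane | CC1=CCC[C@](C)(CC2OCCO2)[C@H]1CC#CC | intermediate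
12 | 2-[(1R,2R)-2-(but-2-yn-1-yl)-1,3-dimethylcyclohex-3-en-1-yl]acetaldehyde | CC1=CCC[C@](C)(CC=O)[C@H]1CC#CC | intermediate
13 | (4aR,8aR)-5,8a-dimethyl-3-(propan-2-ylidene)-1,2,3,4,4a,7,8,8a-octahydronaphthalen-2-ol (trans-fused; eudesma-3,7(11)-dien-8-ol, both C8 epimers) | CC1=CCC[C@]2(C)CC(O)C(=C(C)C)C[C@@H]12 | intermediate
14 | (4aR,8aR)-5,8a-dimethyl-3-(propan-2-ylidene)-3,4,4a,7,8,8a-hexahydronaphthalen-2(1H)-one (eudesma-3,7(11)-dien-8-one) | CC1=CCC[C@]2(C)CC(=O)C(=C(C)C)C[C@@H]12 | intermediate
15 | (4aR,5S,6R,8aR)-5,6-dihydroxy-5,8a-dimethyl-3-(propan-2-ylidene)octahydronaphthalen-2(1H)-one (3α,4α-dihydroxyeudesm-7(11)-en-8-one) | O[C@@H]1CC[C@]2(C)CC(=O)C(=C(C)C)C[C@H]2[C@]1(C)O | intermediate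
16 | (3S)-3-methylpentanoic acid | CC[C@H](C)CC(=O)O | starting material
17 | (3S)-3-methylpentanoic 2,4,6-trichlorobenzoic anhydride | CC[C@H](C)CC(=O)OC(=O)c1c(Cl)cc(Cl)cc1Cl | intermediate (not isolated)
18 | (1S,2R,4aR,8aR)-1-hydroxy-1,4a-dimethyl-6-oxo-7-(propan-2-ylidene)decahydronaphthalen-2-yl (3S)-3-methylpentanoate (4α-hydroxy-8-oxoeudesm-7(11)-en-3α-yl ester) | CC[C@H](C)CC(=O)O[C@@H]1CC[C@]2(C)CC(=O)C(=C(C)C)C[C@H]2[C@]1(C)O | target

## Step count and least certain steps

Total: 9 steps. Longest linear sequence: 9 steps (1 to 18); 16 enters in the last step.

**Step 2 (key step).**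
- What may go wrong: the acetal oxygens can bind aluminium or copper and lower the enantiofacial discrimination. The aluminium-bound enolate can alkylate sluggishly, allowing proton exchange with the product and hence alkylation at C3 or double alkylation. Facial selectivity at C5 may be only modest, because methyl and the CH2-dioxolane arm differ little in size. Lewis-acid opening of the dioxolane is also possible.
- Fallback: the operation is split, setting out from 4 and coming back at 8. The conjugate addition is run as before and 6 is quenched with acetic anhydride to give the isolable enol acetate (3R)-3-(1,3-dioxolan-2-ylmethyl)-3-methylcyclohex-1-en-1-yl acetate F1, on which the enantiomeric purity can be checked. MeLi (2 equiv, THF, 0 °C) then releases the aluminium-free lithium (3R)-3-(1,3-dioxolan-2-ylmethyl)-3-methylcyclohex-1-en-1-olate F2, which is alkylated with 5 in THF/DMPU to give 8. Any C5 epimer, (2S,3R)-2-(but-2-yn-1-yl)-3-(1,3-dioxolan-2-ylmethyl)-3-methylcyclohexan-1-one F3, is separated and re-equilibrated with NaOMe in MeOH to return more 8.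

**Step 6.**
- What may go wrong: oxidative cyclization to a six-membered ring at an aldehyde beside a quaternary carbon may be slow. Uncatalysed methyl addition to the aldehyde and alkyne oligomerization can then compete.
- Fallback: setting out from 12 and coming back at 14 (13 is bypassed). AgSbF6-catalysed intramolecular alkyne–carbonyl metathesis (CH2Cl2, rt) forms C7–C8 as an alkene and turns C11 into a ketone, giving 1-[(4aR,8aR)-4a,8-dimethyl-1,4,4a,5,6,8a-hexahydronaphthalen-2-yl]ethan-1-one F4. 1,2-Addition of MeMgBr/CeCl3 gives the tertiary allylic alcohol 2-[(4aR,8aR)-4a,8-dimethyl-1,4,4a,5,6,8a-hexahydronaphthalen-2-yl]propan-2-ol F5. Babler–Dauben oxidative transposition with pyridinium chlorochromate, (C5H5NH)[CrO3Cl], then moves oxygen to C8 and the alkene to C7=C11, giving 14. This costs one step more and exposes the C3=C4 alkene to a Lewis acid.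

**Step 1.**
- What may go wrong: the β-alkoxy Grignard reagent is a weak nucleophile toward a vinylogous ester and can fragment by β-elimination. The acidic work-up may partly unmask the aldehyde, which would then condense.
- Fallback: setting out from 2 and coming back at 4, with no acid step. Transmetalation of 2 with ZnCl2 gives (1,3-dioxolan-2-ylmethyl)zinc chloride F6, and Pd(PPh3)4-catalysed Negishi coupling with commercial 3-bromocyclohex-2-en-1-one F7 forms the C9–C10 bond and gives 4.

**Step 5.**
- What may go wrong: acid may move the C3=C4 double bond or trigger Prins- or ene-type attack of that alkene on the protonated aldehyde (C4 onto C8, a bridged bicyclo[3.2.1] skeleton).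
- Fallback: setting out from 10 and coming back at 12, with the order of events reversed so that the acetal is cleaved while the ring alkene is still an electron-poor enol triflate. Aqueous HCl in THF gives (5R,6R)-6-(but-2-yn-1-yl)-5-methyl-5-(2-oxoethyl)cyclohex-1-en-1-yl trifluoromethanesulfonate F8. Stille methylation (Me4Sn, LiCl, Pd(PPh3)4, DMF, 60 °C), which tolerates the aldehyde, then gives 12.

## Further compounds

F1 | step 2 | (3R)-3-(1,3-dioxolan-2-ylmethyl)-3-methylcyclohex-1-en-1-yl acetate | CC(=O)OC1=C[C@@](C)(CC2OCCO2)CCC1
F2 | step 2 | lithium (3R)-3-(1,3-dioxolan-2-ylmethyl)-3-methylcyclohex-1-en-1-olate | [Li+].[O-]C1=C[C@@](C)(CC2OCCO2)CCC1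
F3 | step 2 | (2S,3R)-2-(but-2-yn-1-yl)-3-(1,3-dioxolan-2-ylmethyl)-3-methylcyclohexan-1-one | O=C1CCC[C@](C)(CC2OCCO2)[C@@H]1CC#CC
F4 | step 6 | 1-[(4aR,8aR)-4a,8-dimethyl-1,4,4a,5,6,8a-hexahydronaphthalen-2-yl]ethan-1-one | CC(=O)C1=CC[C@@]2(C)CCC=C(C)[C@@H]2C1
F5 | step 6 | 2-[(4aR,8aR)-4a,8-dimethyl-1,4,4a,5,6,8a-hexahydronaphthalen-2-yl]propan-2-ol | CC(C)(O)C1=CC[C@@]2(C)CCC=C(C)[C@@H]2C1
F6 | step 1 | (1,3-dioxolan-2-ylmethyl)zinc chloride | Cl[Zn]CC1OCCO1
F7 | step 1 | 3-bromocyclohex-2-en-1-one | O=C1C=C(Br)CCC1
F8 | step 5 | (5R,6R)-6-(but-2-yn-1-yl)-5-methyl-5-(2-oxoethyl)cyclohex-1-en-1-yl trifluoromethanesulfonate | O=S(=O)(OC1=CCC[C@](C)(CC=O)[C@H]1CC#CC)C(F)(F)F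
A1 | alternative 1 | (4aR,5S,6R,8aR)-6-(benzyloxy)-5-hydroxy-5,8a-dimethyloctahydronaphthalen-2(1H)-one | c1ccccc1CO[C@@H]2CC[C@]3(C)CC(=O)CC[C@H]3[C@]2(C)O
A2 | alternative 1 | (3R,6E)-3-(benzyloxy)-10-(tert-butyldimethylsilyloxy)-6-methylundeca-6,10-dien-2-one | CC(=O)[C@H](OCc1ccccc1)CC/C(C)=C/CCC(=C)O[Si](C)(C)C(C)(C)C
A3 | alternative 2 | (4a'R,5'S,6'R,8a'R)-5',8a'-dimethyloctahydro-1'H-spiro[1,3-dioxolane-2,2'-naphthalene]-5',6'-diol | O[C@@H]1CC[C@]2(C)CC3(OCCO3)CC[C@H]2[C@]1(C)O
A4 | alternative 2 | 3-[(7R,8R)-8-acetyl-7-methyl-1,4-dioxaspiro[4.5]decan-7-yl]propanal | O=CCC[C@]1(C)CC2(OCCO2)CC[C@H]1C(C)=O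
A5 | alternative 3 | 3-methylcyclohex-2-en-1-one | CC1=CC(=O)CCC1
A6 | alternative 3 | propa-1,2-diene | C=C=C
A7 | alternative 3 | 6-methyl-8-methylidenebicyclo[4.2.0]octan-2-one (cis-fused, configuration as drawn) | O=C1CCC[C@]2(C)CC(=C)[C@H]12
A8 | alternative 3 | 6-methylbicyclo[4.2.0]octane-2,8-dione (cis-fused, configuration as drawn) | O=C1CCC[C@]2(C)CC(=O)[C@H]12
A9 | alternative 3 | methyl [(1S)-1-methyl-3-oxocyclohexyl]acetate | COC(=O)C[C@@]1(C)CCCC(=O)C1
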